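**Retrosynthetic overview**

1. Schweinfurthin I comes from bis-MOM ether 23 by a final acetal cleavage, and ring B of 23 comes from one dehydrogenation of vinylogous ester 18.
2. The strategy rests on ring B: a benzene carrying oxygen at C3 and C5 and the stilbene carbon at C1 has the substitution pattern of a 5-alkenylcyclohexane-1,3-dione, two hydrogens below the arene oxidation level.
3. That dione (17) is opened by a Michael–Claisen annulation into dimethyl malonate (two ring carbons) and the (3E,5E)-6-arylhexa-3,5-dien-2-one 12 (C1 to C4 give the other four).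
4. Dienone 12 comes from two stabilized-ylide Wittig homologations of aldehyde 8, which comes from 3-bromo-4-hydroxybenzaldehyde and geranyl bromide by an aryl-copper SN2 coupling.
5. Ring order: ring A is bought and geranylated first; ring B is closed in step 7 and aromatized in step 11.

Key step: step 7

Remark: Ar stands for 3-geranyl-4-(methoxymethoxy)phenyl and geranyl for (2E)-3,7-dimethylocta-2,6-dien-1-yl. Compounds 14 to 16, 18 and 19 to 21 are racemic (diastereomer mixtures where two stereocentres are present); this is assumed to be harmless because every ring stereocentre is destroyed before the target.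

**Route**

Step 1
Reactants: 1 3-bromo-4-hydroxybenzaldehyde
Product: 2 2-bromo-4-(1,3-dioxolan-2-yl)phenol
Conditions: ethylene glycol (3 equiv), p-TsOH·H2O (cat.), toluene, Dean–Stark reflux; NaHCO3 wash, used directly
Reagents that add atoms: ethylene glycol, OCCO
Why: Acid-catalysed acetalization driven by azeotropic removal of water masks the aldehyde before any acid-labile group is present, and the ortho bromine tempers the donor strength of the free phenol so that the acetal should be stable enough to carry forward after a basic work-up.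

Step 2
Reactants: 2 2-bromo-4-(1,3-dioxolan-2-yl)phenol
Product: 3 2-[3-bromo-4-(methoxymethoxy)phenyl]-1,3-dioxolane
Conditions: MOMCl (1.5 equiv), iPr2NEt (2 equiv), CH2Cl2, 0 °C to rt
Reagents that add atoms: chloromethyl methyl ether (MOMCl), COCCl
Why: Williamson-type O-alkylation of the phenol under amine-buffered conditions should leave the dioxolane intact and installs an ether that will stabilize the ortho-lithio species by chelation.

Step 3
Reactants: 3 2-[3-bromo-4-(methoxymethoxy)phenyl]-1,3-dioxolane; 4 geranyl bromide
Product: 7 2-[3-geranyl-4-(methoxymethoxy)phenyl]-1,3-dioxolane, via aryllithium 5 (not isolated), via arylcopper 6 (not isolated)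
Conditions: n-BuLi (1.05 equiv), THF, −78 °C; CuBr·SMe2 (1.1 equiv), −78 to −40 °C; then 4 (1.2 equiv), −78 °C to rt
Reagents that add atoms: none
Why: Bromine–lithium exchange is faster than any deprotonation at −78 °C, and the arylcopper obtained by transmetalation should displace the primary allylic bromide in an SN2 sense without allylic transposition, so the E trisubstituted olefin of the geranyl unit is carried over unchanged.

Step 4
Reactants: 7 2-[3-geranyl-4-(methoxymethoxy)phenyl]-1,3-dioxolane
Product: 8 3-geranyl-4-(methoxymethoxy)benzaldehyde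
Conditions: PPTS (0.2 equiv), acetone–H2O (10:1), 40 °C
Reagents that add atoms: water, O
Why: Acetal hydrolysis through a para-alkoxy-stabilized benzylic oxocarbenium ion is far faster than cleavage of the formaldehyde-derived MOM acetal, and a pyridinium acid is too weak to protonate the geranyl olefins.

Step 5
Reactants: 8 3-geranyl-4-(methoxymethoxy)benzaldehyde; 9 (triphenylphosphoranylidene)acetaldehyde
Product: 10 (2E)-3-[3-geranyl-4-(methoxymethoxy)phenyl]prop-2-enal
Conditions: 9 (1.15 equiv), toluene, 80 °C, stopped at full consumption of 8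
Reagents that add atoms: none
Why: Wittig olefination with a stabilized formylmethylene ylide is E-selective through the reversible, thermodynamically controlled oxaphosphetane pathway, and a small excess of ylide limits a second homologation of the enal.

Step 6
Reactants: 10 (2E)-3-[3-geranyl-4-(methoxymethoxy)phenyl]prop-2-enal; 11 1-(triphenylphosphoranylidene)propan-2-one
Product: 12 (3E,5E)-6-[3-geranyl-4-(methoxymethoxy)phenyl]hexa-3,5-dien-2-one
Conditions: 11 (1.5 equiv), toluene, 90 °C
Reagents that add atoms: none
Why: A second Wittig olefination with the stabilized acetonyl ylide should give the new enone olefin as the E isomer and does not touch the existing E styryl olefin.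

Step 7
Reactants: 12 (3E,5E)-6-[3-geranyl-4-(methoxymethoxy)phenyl]hexa-3,5-dien-2-one; 13 dimethyl malonate
Product: 15 methyl 2,4-dioxo-6-[(E)-2-Ar-vinyl]cyclohexane-1-carboxylate (crude keto/enol and diastereomer mixture), via Michael adduct 14 (not isolated)
Conditions: 13 (1.2 equiv), NaOMe (1.3 equiv), MeOH, reflux; then cold 1 M HCl to pH 3–4 at 0 °C, extraction, used crude
Reagents that add atoms: none
Why: Methoxide deprotonates 13 and the malonate anion adds reversibly to C4 of dienone 12 to give adduct 14, whose methyl-ketone enolate (formed at the C1 methyl by proton transfer) attacks one ester carbonyl and expels methoxide, so the two new bonds are malonate carbon to C4 and C1 to ester carbonyl. This is the classical Michael–Claisen cyclohexane-1,3-dione annulation of a malonate with an enone, applied here to a styryl-substituted enone. The carbocycle that becomes ring B closes in a 6-(enolendo)-exo-trig mode, and deprotonation of the resulting beta-dicarbonyl by methoxide makes the closure irreversible. The two ring stereocentres (C1 bearing the ester, C6 bearing the styryl group) form without external control, C1 being epimerizable toward the trans isomer, and both are erased later, so a racemic diastereomer mixture is acceptable. The step needs 1,4- rather than 1,6-addition: the 1,4-adduct keeps the aryl-conjugated E olefin, the conjugate addition is reversible under methoxide, and only the 1,4-adduct can reach a six-membered ring in the irreversible Claisen step, which drains the equilibrium. The geranyl olefins, the E styryl olefin and the aryl MOM ether are inert to NaOMe in methanol, and the methyl ester/methoxide pairing rules out transesterification scrambling.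

Step 8
Reactants: 15 methyl 2,4-dioxo-6-[(E)-2-Ar-vinyl]cyclohexane-1-carboxylate
Product: 17 5-[(E)-2-Ar-vinyl]cyclohexane-1,3-dione, via keto acid 16 (not isolated)
Conditions: 2 M aq. NaOH (3 equiv), MeOH, 70 °C; then 1 M HCl to pH 4 at 0 °C, warmed to 55 °C until gas evolution ends
Reagents that add atoms: none
Why: Saponification of the ester followed by loss of CO2 from the beta-keto acid through the usual six-membered transition state should occur at a pH and temperature at which the aryl MOM ether and the geranyl chain survive, and it removes the stereocentre at the former C1.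

Step 9
Reactants: 17 5-[(E)-2-Ar-vinyl]cyclohexane-1,3-dione
Product: 18 3-(methoxymethoxy)-5-[(E)-2-Ar-vinyl]cyclohex-2-en-1-one (racemic)
Conditions: MOMCl (1.2 equiv), iPr2NEt (1.5 equiv), CH2Cl2, 0 °C; chromatography on Et3N-deactivated silica
Reagents that add atoms: chloromethyl methyl ether (MOMCl), COCCl
Why: The hard oxocarbenium-like electrophile alkylates the ambident dione enolate on oxygen, and because the dione is symmetric only one vinylogous ester can form.

Step 10
Reactants: 18 3-(methoxymethoxy)-5-[(E)-2-Ar-vinyl]cyclohex-2-en-1-one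
Product: 20 3-(methoxymethoxy)-6-(phenylselanyl)-5-[(E)-2-Ar-vinyl]cyclohex-2-en-1-one (trans isomer expected to predominate), via lithium dienolate 19 (not isolated)
Conditions: LiN(iPr)2 (1.1 equiv), THF, −78 °C; PhSeCl (1.05 equiv) in THF added quickly, −78 °C
Reagents that add atoms: phenylselenyl chloride (PhSeCl), Cl[Se]c1ccccc1
Why: Kinetic deprotonation of a vinylogous ester occurs at the alpha-prime carbon C6, and the cross-conjugated enolate is selenenylated there, anti to the C5 substituent, much faster than PhSeCl can add to the isolated olefins at −78 °C.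

Step 11
Reactants: 20 3-(methoxymethoxy)-6-(phenylselanyl)-5-[(E)-2-Ar-vinyl]cyclohex-2-en-1-one
Product: 23 3-[(E)-2-Ar-vinyl]-5-(methoxymethoxy)phenol, via selenoxide 21 (not isolated), via cyclohexadienone 22 (not isolated)
Conditions: mCPBA (1.0 equiv), CH2Cl2, −78 °C; then iPr2NH (3 equiv), −78 °C to rt
Reagents that add atoms: none
Why: Selenide oxidation outruns olefin epoxidation at −78 °C, the selenoxide undergoes syn-elimination toward the only available beta-hydrogen at C5 (the cis selenide can equilibrate by enolization at C6 under the amine), and the resulting cyclohexa-2,5-dienone with a CH2 at C4 is the keto tautomer of a phenol and should aromatize irreversibly while the amine scavenges the electrophilic selenium by-product.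

Step 12
Reactants: 23 3-[(E)-2-Ar-vinyl]-5-(methoxymethoxy)phenol
Product: 24 schweinfurthin I
Conditions: p-TsOH·H2O (0.5 equiv), MeOH (dilute), rt, quenched with NaHCO3 as soon as 23 is consumed
Reagents that add atoms: none
Why: Acid-catalysed transacetalization to methanol removes both aryl MOM groups as dimethoxymethane under conditions mild enough that protonation of the trisubstituted geranyl olefins should remain slow.

**Compound list**

1 | 3-bromo-4-hydroxybenzaldehyde | O=Cc1ccc(O)c(Br)c1 | starting material
2 | 2-bromo-4-(1,3-dioxolan-2-yl)phenol | Oc1ccc(C2OCCO2)cc1Br | intermediate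
3 | 2-[3-bromo-4-(methoxymethoxy)phenyl]-1,3-dioxolane | COCOc1ccc(C2OCCO2)cc1Br | intermediate
4 | geranyl bromide, (2E)-1-bromo-3,7-dimethylocta-2,6-diene | CC(C)=CCC/C(C)=C/CBr | starting material
5 | [5-(1,3-dioxolan-2-yl)-2-(methoxymethoxy)phenyl]lithium | [Li]c1cc(C2OCCO2)ccc1OCOC | intermediate
6 | [5-(1,3-dioxolan-2-yl)-2-(methoxymethoxy)phenyl]copper | [Cu]c1cc(C2OCCO2)ccc1OCOC | intermediate
7 | 2-[3-geranyl-4-(methoxymethoxy)phenyl]-1,3-dioxolane | CC(C)=CCC/C(C)=C/Cc1cc(C2OCCO2)ccc1OCOC | intermediate
8 | 3-geranyl-4-(methoxymethoxy)benzaldehyde | CC(C)=CCC/C(C)=C/Cc1cc(C=O)ccc1OCOC | intermediate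
9 | (triphenylphosphoranylidene)acetaldehyde | O=CC=P(c1ccccc1)(c1ccccc1)c1ccccc1 | starting material
10 | (2E)-3-[3-geranyl-4-(methoxymethoxy)phenyl]prop-2-enal | CC(C)=CCC/C(C)=C/Cc1cc(/C=C/C=O)ccc1OCOC | intermediate
11 | 1-(triphenylphosphoranylidene)propan-2-one | CC(=O)C=P(c1ccccc1)(c1ccccc1)c1ccccc1 | starting material
12 | (3E,5E)-6-[3-geranyl-4-(methoxymethoxy)phenyl]hexa-3,5-dien-2-one | CC(C)=CCC/C(C)=C/Cc1cc(/C=C/C=C/C(C)=O)ccc1OCOC | intermediate
13 | dimethyl malonate | COC(=O)CC(=O)OC | starting material
14 | dimethyl 2-[(1E)-1-Ar-5-oxohex-1-en-3-yl]malonate (racemic Michael adduct) | CC(C)=CCC/C(C)=C/Cc1cc(/C=C/C(CC(C)=O)C(C(=O)OC)C(=O)OC)ccc1OCOC | intermediate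
15 | methyl 2,4-dioxo-6-[(E)-2-Ar-vinyl]cyclohexane-1-carboxylate (racemic, diastereomer mixture) | CC(C)=CCC/C(C)=C/Cc1cc(/C=C/C2CC(=O)CC(=O)C2C(=O)OC)ccc1OCOC | intermediate
16 | 2,4-dioxo-6-[(E)-2-Ar-vinyl]cyclohexane-1-carboxylic acid (racemic, diastereomer mixture) | CC(C)=CCC/C(C)=C/Cc1cc(/C=C/C2CC(=O)CC(=O)C2C(=O)O)ccc1OCOC | intermediate
17 | 5-[(E)-2-Ar-vinyl]cyclohexane-1,3-dione | CC(C)=CCC/C(C)=C/Cc1cc(/C=C/C2CC(=O)CC(=O)C2)ccc1OCOC | intermediate
18 | 3-(methoxymethoxy)-5-[(E)-2-Ar-vinyl]cyclohex-2-en-1-one (racemic) | CC(C)=CCC/C(C)=C/Cc1cc(/C=C/C2CC(=O)C=C(OCOC)C2)ccc1OCOC | intermediate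
19 | lithium 5-(methoxymethoxy)-3-[(E)-2-Ar-vinyl]cyclohexa-1,5-dien-1-olate (kinetic C6 enolate of 18) | CC(C)=CCC/C(C)=C/Cc1cc(/C=C/C2C=C(O[Li])C=C(OCOC)C2)ccc1OCOC | intermediate
20 | 3-(methoxymethoxy)-6-(phenylselanyl)-5-[(E)-2-Ar-vinyl]cyclohex-2-en-1-one (racemic, mainly trans) | CC(C)=CCC/C(C)=C/Cc1cc(/C=C/C2CC(OCOC)=CC(=O)C2[Se]c3ccccc3)ccc1OCOC | intermediate
21 | 3-(methoxymethoxy)-6-(phenylseleninyl)-5-[(E)-2-Ar-vinyl]cyclohex-2-en-1-one (selenoxide, diastereomer mixture) | CC(C)=CCC/C(C)=C/Cc1cc(/C=C/C2CC(OCOC)=CC(=O)C2[Se](=O)c3ccccc3)ccc1OCOC | intermediate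
22 | 3-(methoxymethoxy)-5-[(E)-2-Ar-vinyl]cyclohexa-2,5-dien-1-one | CC(C)=CCC/C(C)=C/Cc1cc(/C=C/C2=CC(=O)C=C(OCOC)C2)ccc1OCOC | intermediate
23 | 3-[(E)-2-[3-geranyl-4-(methoxymethoxy)phenyl]vinyl]-5-(methoxymethoxy)phenol | CC(C)=CCC/C(C)=C/Cc1cc(/C=C/c2cc(O)cc(OCOC)c2)ccc1OCOC | intermediate
24 | schweinfurthin I, 5-[(E)-2-(3-geranyl-4-hydroxyphenyl)vinyl]benzene-1,3-diol | CC(C)=CCC/C(C)=C/Cc1cc(/C=C/c2cc(O)cc(O)c2)ccc1O | target

**Step count**

Total steps: 12. Longest linear sequence: 12 steps, from 1 to 24.

**Steps most likely to fail**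

Step 7. The malonate may add at the remote C6 terminus of the dienone (1,6-addition), or the dienone may oligomerize under alkoxide faster than the ring closes. The fallback gives up the annulation for a convergent stilbene construction; it sets out from aldehyde 8 and returns to the route at the target 24. Methylenation of 8 with Ph3P=CH2 (from methyltriphenylphosphonium bromide and KOtBu, THF, 0 °C) should give the styrene 2-geranyl-1-(methoxymethoxy)-4-vinylbenzene F1. Commercial 5-bromoresorcinol is converted with MOMCl and iPr2NEt into 1-bromo-3,5-bis(methoxymethoxy)benzene F2. A Mizoroki–Heck coupling of F1 with F2 (Pd(OAc)2, P(o-tol)3, Et3N, DMF, 100 °C) should give the tris-MOM (E)-stilbene 1-geranyl-2-(methoxymethoxy)-5-[(E)-2-[3,5-bis(methoxymethoxy)phenyl]vinyl]benzene F3. Its three acetals are removed under the conditions of step 12 to give 24.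

Step 11. The oxidant may epoxidize the geranyl olefins, the selenium by-product may selenenylate the newly formed electron-rich phenol, and the cis selenide may fail to eliminate. The fallback avoids selenium; it sets out from vinylogous ester 18 and returns at phenol 23. The kinetic enolate of 18 (LiN(iPr)2, THF, −78 °C) is trapped with Me3SiCl to give the silyl dienol ether 1-(trimethylsilyloxy)-3-(methoxymethoxy)-5-[(E)-2-Ar-vinyl]cyclohexa-1,3-diene F4. A Saegusa–Ito dehydrosilylation with Pd(OAc)2 in MeCN at rt (the divalent palladium acetate is reduced to zerovalent palladium) should give dienone 22, which tautomerizes to 23.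

Step 12. Protonation of the geranyl olefins may lead to cyclization onto the freed ortho phenol (chroman formation) or to cation–olefin cyclization before both acetals are cleaved. The fallback removes the acetals without protic acid; it sets out from 23 and returns at 24. Treatment of 23 with Me3SiOTf and 2,2'-bipyridyl in CH2Cl2 at 0 °C should convert both aryl MOM ethers (and the free phenol) into silyl ethers, giving the tris(trimethylsilyl) ether of schweinfurthin I F5. Hydrolysis of F5 with water in THF at rt then liberates 24.

**Further compounds**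

F1 | step 7 | 2-geranyl-1-(methoxymethoxy)-4-vinylbenzene | CC(C)=CCC/C(C)=C/Cc1cc(C=C)ccc1OCOC
F2 | step 7 | 1-bromo-3,5-bis(methoxymethoxy)benzene | COCOc1cc(Br)cc(OCOC)c1
F3 | step 7 | 1-geranyl-2-(methoxymethoxy)-5-[(E)-2-[3,5-bis(methoxymethoxy)phenyl]vinyl]benzene | CC(C)=CCC/C(C)=C/Cc1cc(/C=C/c2cc(OCOC)cc(OCOC)c2)ccc1OCOC
F4 | step 11 | 1-(trimethylsilyloxy)-3-(methoxymethoxy)-5-[(E)-2-Ar-vinyl]cyclohexa-1,3-diene (racemic) | CC(C)=CCC/C(C)=C/Cc1cc(/C=C/C2C=C(O[Si](C)(C)C)C=C(OCOC)C2)ccc1OCOC
F5 | step 12 | tris(trimethylsilyl) ether of schweinfurthin I | CC(C)=CCC/C(C)=C/Cc1cc(/C=C/c2cc(O[Si](C)(C)C)cc(O[Si](C)(C)C)c2)ccc1O[Si](C)(C)C
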